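## Retrosynthetic overview

1. Numbering: lactone O1, C2(=O), C3=C4, C5, C6, C7; chain B C8–C13; chain A on C3. The five carbons C7–C8–C9–C10–C11 (C7 bearing CH3 and C6, C8 bearing OH) are read as the ring of a 2,2-disubstituted 3-hydroxycyclopentanone with C11 as the ketone. O1 is then an oxygen atom slipped into the C7–C11 bond.
2. The oxepinone is formed last: O1–C2 by Yamaguchi lactonisation, and C3=C4 by Z-selective Ando olefination of the C4 aldehyde with a chain-A phosphonate (from propargyl alcohol and the Ando reagent).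
3. Chain B: the Z-C11=C12 alkene comes from a C11≡C12–C13 ynoate and Me2CuLi. The alkyne comes from the lactol of a temporary δ-lactone (O1, C7, C8, C9, C10, C11).
4. The δ-lactone comes from Baeyer–Villiger ring expansion of the cyclopentanone. C7 and C8 are set together beforehand by CBS mono-reduction of the prochiral dione made from 2-methylcyclopentane-1,3-dione and acrolein.
5. Ring order: cyclopentane (purchased), then δ-lactone (step 5, opened in steps 6–7), then seven-membered lactone (step 22).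

Key step: step 5

Remark: target locants (O1, C2–C13) are used throughout. The (S)-oxazaborolidine is assigned from the usual model with quaternary C7 as the large group, and the sense of induction should be confirmed on compound 5 by Mosher ester analysis.

## Route

Step 1
Reactants: 1 2-methylcyclopentane-1,3-dione; 2 acrolein
Product: 3 3-(1-methyl-2,5-dioxocyclopentyl)propanal
Conditions: 2 (1.5 equiv), H2O, rt
Reagents that add atoms: none
Why: Michael addition of the acidic cyclic 1,3-dione to acrolein needs no added base in water, and C-alkylation at the methyl-bearing carbon builds the quaternary, still achiral C7 together with C4–C6.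

Step 2
Reactants: 3 3-(1-methyl-2,5-dioxocyclopentyl)propanal
Product: 4 2-[2-(1,3-dioxolan-2-yl)ethyl]-2-methylcyclopentane-1,3-dione
Conditions: ethylene glycol (1.1 equiv), pyridinium p-toluenesulfonate (5 mol %), benzene, reflux, Dean–Stark trap
Reagents that add atoms: ethylene glycol, OCCO
Why: Acid-catalysed acetalisation is chemoselective because the unhindered aldehyde reacts far faster than the two ring ketones flanking the quaternary carbon, and azeotropic removal of water drives it to completion.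

Step 3
Reactants: 4 2-[2-(1,3-dioxolan-2-yl)ethyl]-2-methylcyclopentane-1,3-dione
Product: 5 (2R,3R)-2-[2-(1,3-dioxolan-2-yl)ethyl]-3-hydroxy-2-methylcyclopentan-1-one (OH cis to the side chain)
Conditions: (S)-2-methyl-CBS-oxazaborolidine [(3aS)-1-methyl-3,3-diphenyltetrahydro-1H,3H-pyrrolo[1,2-c][1,3,2]oxazaborole] (20 mol %), catecholborane (1.3 equiv), N,N-diethylaniline, toluene, −78 → −40 °C; MeOH, then pH 7 buffer
Reagents that add atoms: none
Why: In this Corey–Bakshi–Shibata reduction used as a desymmetrisation, the catalyst binds one of the two enantiotopic carbonyl groups with C7 as the large group and should give the (R)-carbinol at C8, while hydride enters from the ring face carrying the small methyl group, so OH ends cis to the side chain and C7 becomes (R) in the same event.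

Step 4
Reactants: 5 (2R,3R)-2-[2-(1,3-dioxolan-2-yl)ethyl]-3-hydroxy-2-methylcyclopentan-1-one
Product: 6 (2R,3R)-3-(tert-butyldimethylsilyloxy)-2-[2-(1,3-dioxolan-2-yl)ethyl]-2-methylcyclopentan-1-one
Conditions: TBSCl (1.5 equiv), imidazole (3 equiv), DMF, rt → 40 °C
Reagents that add atoms: tert-butyldimethylsilyl chloride, CC(C)(C)[Si](C)(C)Cl
Why: Standard imidazole-promoted silylation blocks retro-aldol opening of the ketol, and the chloride is used instead of a silyl triflate because triflate with a pyridine base would attack the dioxolane.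

Step 5
Reactants: 6 (2R,3R)-3-(tert-butyldimethylsilyloxy)-2-[2-(1,3-dioxolan-2-yl)ethyl]-2-methylcyclopentan-1-one
Product: 8 (5R,6R)-5-(tert-butyldimethylsilyloxy)-6-[2-(1,3-dioxolan-2-yl)ethyl]-6-methyltetrahydro-2H-pyran-2-one, via Criegee adduct 7 (not isolated)
Conditions: mCPBA (3 equiv), NaHCO3 (6 equiv), CH2Cl2, 0 °C → rt
Reagents that add atoms: 3-chloroperbenzoic acid, OOC(=O)c1cccc(Cl)c1
Why: The peracid adds to the C11 carbonyl to give Criegee adduct 7, in which the C7–C11 bond lying antiperiplanar to the O–O bond shifts to oxygen while 3-chlorobenzoate departs. The closest known reaction type is the Baeyer–Villiger oxidation of 2,2-disubstituted cyclopentanones obtained from mono-reduced cyclopentane-1,3-diones, which is established chemistry. The six-membered lactone ring (O1, C7, C8, C9, C10, C11) is formed by ring expansion through a 1,2-shift and not by cyclisation of an open chain. No stereocentre is created: C7 migrates with retention, so the (R) centre set in step 3 becomes the tertiary C–O centre unchanged, and C8 is a spectator. The selectivity needed is migration of C7 instead of C10, and it is secured by the much better ability of fully substituted C7 to carry partial positive charge than the C10 methylene, an advantage that the inductive effect of the C8 silyloxy group should not cancel. Chemoselectivity follows from the absence of any alkene at this stage, and solid NaHCO3 keeps the medium neutral for the dioxolane and the silyl ether.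

Step 6
Reactants: 8 (5R,6R)-5-(tert-butyldimethylsilyloxy)-6-[2-(1,3-dioxolan-2-yl)ethyl]-6-methyltetrahydro-2H-pyran-2-one
Product: 9 (5R,6R)-5-(tert-butyldimethylsilyloxy)-6-[2-(1,3-dioxolan-2-yl)ethyl]-6-methyltetrahydro-2H-pyran-2-ol (anomeric mixture)
Conditions: i-Bu2AlH (1.2 equiv), CH2Cl2, −78 °C; aq. KNaC4H4O6
Reagents that add atoms: none
Why: Partial lactone reduction with about one equivalent of i-Bu2AlH stops at the tetrahedral stage at low temperature and releases the lactol on work-up, while the acetal and silyl ether are inert.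

Step 7
Reactants: 9 (5R,6R)-5-(tert-butyldimethylsilyloxy)-6-[2-(1,3-dioxolan-2-yl)ethyl]-6-methyltetrahydro-2H-pyran-2-ol
Product: 11 (3R,4R)-4-(tert-butyldimethylsilyloxy)-1-(1,3-dioxolan-2-yl)-3-methyloct-7-yn-3-ol, via open hydroxy aldehyde 10 (not isolated)
Conditions: dimethyl (1-diazo-2-oxopropyl)phosphonate (2 equiv), K2CO3 (3 equiv), MeOH, 0 °C → rt
Reagents that add atoms: dimethyl (1-diazo-2-oxopropyl)phosphonate, CC(=O)C(=[N+]=[N-])P(=O)(OC)OC
Why: The Ohira–Bestmann (Seyferth–Gilbert) homologation drains the lactol through its open form 10, makes C11 the inner alkyne carbon, adds C12 and frees the C7 tertiary alcohol, while the TBS group should stay on the less crowded secondary oxygen.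

Step 8
Reactants: 11 (3R,4R)-4-(tert-butyldimethylsilyloxy)-1-(1,3-dioxolan-2-yl)-3-methyloct-7-yn-3-ol
Product: 12 methyl (6R,7R)-6-(tert-butyldimethylsilyloxy)-9-(1,3-dioxolan-2-yl)-7-(methoxycarbonyloxy)-7-methylnon-2-ynoate
Conditions: n-BuLi (2.3 equiv), THF, −78 °C; ClCO2Me (4 equiv), −78 → 0 °C
Reagents that add atoms: methyl chloroformate, COC(=O)Cl
Why: Double deprotonation followed by acylation with excess chloroformate (alkynyllithium methoxycarbonylation) adds C13 and deliberately caps the tertiary alkoxide as a methyl carbonate, which removes the C- versus O-acylation question; any material left free on oxygen converges again at compound 15, and the low temperature suppresses an O-to-O silyl shift.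

Step 9
Reactants: 12 methyl (6R,7R)-6-(tert-butyldimethylsilyloxy)-9-(1,3-dioxolan-2-yl)-7-(methoxycarbonyloxy)-7-methylnon-2-ynoate
Product: 14 methyl (2Z,6R,7R)-6-(tert-butyldimethylsilyloxy)-9-(1,3-dioxolan-2-yl)-7-(methoxycarbonyloxy)-3,7-dimethylnon-2-enoate, via alkenylcuprate 13 (not isolated)
Conditions: Me2CuLi (from CuI and MeLi, 2 equiv), THF, −78 °C; AcOH in THF, −78 °C
Reagents that add atoms: lithium dimethylcuprate, [Li+].C[Cu-]C (made from methyllithium, [Li]C, and CuI)
Why: Syn-carbocupration of the 2-ynoate puts the new methyl on C11 and copper on C12 on the same side, and protonation of 13 with retention at −78 °C leaves C10 cis to the ester (Z) before any equilibration through an allenolate can occur.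

Step 10
Reactants: 14 methyl (2Z,6R,7R)-6-(tert-butyldimethylsilyloxy)-9-(1,3-dioxolan-2-yl)-7-(methoxycarbonyloxy)-3,7-dimethylnon-2-enoate
Product: 15 (2Z,6R,7R)-6-(tert-butyldimethylsilyloxy)-9-(1,3-dioxolan-2-yl)-3,7-dimethylnon-2-ene-1,7-diol
Conditions: i-Bu2AlH (7 equiv), CH2Cl2, −78 → 0 °C; aq. KNaC4H4O6
Reagents that add atoms: none
Why: i-Bu2AlH reduces the enoate in 1,2-fashion to the allylic alcohol without touching the alkene geometry and cleaves the carbonate reductively, so the temporary O-protection costs no separate step.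

Step 11
Reactants: 15 (2Z,6R,7R)-6-(tert-butyldimethylsilyloxy)-9-(1,3-dioxolan-2-yl)-3,7-dimethylnon-2-ene-1,7-diol
Product: 16 (3R,4R,7Z)-4-(tert-butyldimethylsilyloxy)-9-(tert-butyldiphenylsilyloxy)-1-(1,3-dioxolan-2-yl)-3,7-dimethylnon-7-en-3-ol
Conditions: TBDPSCl (1.1 equiv), imidazole (2 equiv), CH2Cl2, 0 °C → rt
Reagents that add atoms: tert-butyldiphenylsilyl chloride, CC(C)(C)[Si](Cl)(c1ccccc1)c1ccccc1
Why: Silylation discriminates on steric grounds between the primary allylic and the crowded tertiary hydroxyl, and TBDPS is chosen because it must outlast the later removal of a triethylsilyl ether.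

Step 12
Reactants: 16 (3R,4R,7Z)-4-(tert-butyldimethylsilyloxy)-9-(tert-butyldiphenylsilyloxy)-1-(1,3-dioxolan-2-yl)-3,7-dimethylnon-7-en-3-ol
Product: 19 (4R,5R,8Z)-5-(tert-butyldimethylsilyloxy)-10-(tert-butyldiphenylsilyloxy)-4,8-dimethyl-4-(triethylsilyloxy)dec-8-enal, via triethylsilyl ether 17 (not isolated), via lutidinium triflate 18 (not isolated)
Conditions: TESOTf (1.3 equiv), 2,6-lutidine (6 equiv), CH2Cl2, −40 °C; TESOTf (2.5 equiv), 0 °C; H2O, rt
Reagents that add atoms: triethylsilyl trifluoromethanesulfonate, CC[Si](CC)(CC)OS(=O)(=O)C(F)(F)F; water, O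
Why: The silyl triflate with 2,6-lutidine first silylates C7–OH and then, at 0 °C, opens the dioxolane to salt 18, which water converts to the aldehyde (known non-acidic acetal cleavage), so all silyl ethers survive and the masked C7 oxygen can neither close on C4 to a lactol nor add later to the enoate.

Step 13
Reactants: 20 propargyl alcohol
Product: 22 (Z)-3-iodo-2-methylprop-2-en-1-ol, via magnesacycle 21 (not isolated)
Conditions: MeMgBr (3 equiv), CuI (15 mol %), THF/Et2O, −10 °C → rt; I2, 0 °C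
Reagents that add atoms: methylmagnesium bromide, C[Mg]Br; iodine, II
Why: Copper-catalysed, alkoxide-directed anti-carbomagnesiation of propargyl alcohol puts methyl on the inner carbon and magnesium on the terminus cis to CH2O in five-membered chelate 21, and iodinolysis with retention gives the Z-iodide.

Step 14
Reactants: 22 (Z)-3-iodo-2-methylprop-2-en-1-ol
Product: 23 tert-butyl{[(2Z)-3-iodo-2-methylprop-2-en-1-yl]oxy}diphenylsilane
Conditions: TBDPSCl (1.1 equiv), imidazole (2 equiv), CH2Cl2, rt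
Reagents that add atoms: tert-butyldiphenylsilyl chloride, CC(C)(C)[Si](Cl)(c1ccccc1)c1ccccc1
Why: Routine silylation of a primary allylic alcohol gives chain A the same robust group as C13–O.

Step 15
Reactants: 23 tert-butyl{[(2Z)-3-iodo-2-methylprop-2-en-1-yl]oxy}diphenylsilane
Product: 24 tert-butyl{[(2Z)-2-methylpenta-2,4-dien-1-yl]oxy}diphenylsilane
Conditions: tributyl(vinyl)stannane (1.2 equiv), PdCl2(MeCN)2 (5 mol %), DMF, rt
Reagents that add atoms: tributyl(vinyl)stannane, C=C[Sn](CCCC)(CCCC)CCCC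
Why: Stille coupling of an alkenyl iodide proceeds with retention at room temperature and avoids an alkenyllithium, which in this Z-series could suffer a 1,4 oxygen-to-carbon silyl shift.

Step 16
Reactants: 24 tert-butyl{[(2Z)-2-methylpenta-2,4-dien-1-yl]oxy}diphenylsilane
Product: 26 (3Z)-5-(tert-butyldiphenylsilyloxy)-4-methylpent-3-en-1-ol, via B-alkyl-9-BBN 25 (not isolated)
Conditions: 9-borabicyclo[3.3.1]nonane (1.1 equiv), THF, 0 °C → rt; aq. NaOH, H2O2, 0 °C
Reagents that add atoms: hydrogen peroxide, OO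
Why: In this hydroboration–oxidation the bulky borane adds anti-Markovnikov to the monosubstituted vinyl group only, because the trisubstituted alkene is too hindered, so the Z-geometry is untouched.

Step 17
Reactants: 26 (3Z)-5-(tert-butyldiphenylsilyloxy)-4-methylpent-3-en-1-ol
Product: 27 tert-butyl{[(2Z)-5-iodo-2-methylpent-2-en-1-yl]oxy}diphenylsilane
Conditions: I2 (1.2 equiv), PPh3 (1.2 equiv), imidazole (2.5 equiv), CH2Cl2, 0 °C → rt
Reagents that add atoms: iodine, II
Why: Appel-type iodination converts the primary alcohol by SN2 displacement of the oxyphosphonium group under nearly neutral conditions.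

Step 18
Reactants: 27 tert-butyl{[(2Z)-5-iodo-2-methylpent-2-en-1-yl]oxy}diphenylsilane; 28 ethyl 2-(diphenoxyphosphoryl)acetate
Product: 29 ethyl (5Z)-7-(tert-butyldiphenylsilyloxy)-2-(diphenoxyphosphoryl)-6-methylhept-5-enoate (racemic at C2)
Conditions: 28 (1.5 equiv), NaH (1.4 equiv), THF/DMF, 0 °C; 27, rt → 50 °C
Reagents that add atoms: none
Why: SN2 alkylation of the soft, weakly basic phosphonoacetate carbanion with a primary iodide should outrun elimination, excess 28 limits double alkylation, and a non-nucleophilic base spares the aryl phosphonate esters.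

Step 19
Reactants: 19 (4R,5R,8Z)-5-(tert-butyldimethylsilyloxy)-10-(tert-butyldiphenylsilyloxy)-4,8-dimethyl-4-(triethylsilyloxy)dec-8-enal; 29 ethyl (5Z)-7-(tert-butyldiphenylsilyloxy)-2-(diphenoxyphosphoryl)-6-methylhept-5-enoate
Product: 30 ethyl (2Z,6R,7R,10Z)-7-(tert-butyldimethylsilyloxy)-12-(tert-butyldiphenylsilyloxy)-2-[(3Z)-5-(tert-butyldiphenylsilyloxy)-4-methylpent-3-en-1-yl]-6,10-dimethyl-6-(triethylsilyloxy)dodeca-2,10-dienoate
Conditions: 29 (1.3 equiv), NaH (1.25 equiv), THF, 0 °C; 19, −78 → 0 °C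
Reagents that add atoms: none
Why: In the Ando variant of the Horner–Wadsworth–Emmons reaction, the electron-poor diaryl phosphonate collapses quickly from the kinetically formed adduct, so C5 should end cis to the ester (Z), a preference that α-alkyl substitution on the reagent reinforces.

Step 20
Reactants: 30 the ethyl ester of step 19
Product: 31 (2Z,6R,7R,10Z)-7-(tert-butyldimethylsilyloxy)-12-(tert-butyldiphenylsilyloxy)-2-[(3Z)-5-(tert-butyldiphenylsilyloxy)-4-methylpent-3-en-1-yl]-6,10-dimethyl-6-(triethylsilyloxy)dodeca-2,10-dienoic acid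
Conditions: LiOH (10 equiv), THF/MeOH/H2O, 45 °C; 0.5 M HCl to pH 4, 0 °C
Reagents that add atoms: lithium hydroxide, [Li+].[OH-]
Why: Saponification is carried out while C7–O is still silylated, so no alkoxide is available for conjugate addition to C4, and all four silyl ethers tolerate aqueous LiOH.

Step 21
Reactants: 31 the triethylsilyl-protected acid of step 20
Product: 32 (2Z,6R,7R,10Z)-7-(tert-butyldimethylsilyloxy)-12-(tert-butyldiphenylsilyloxy)-2-[(3Z)-5-(tert-butyldiphenylsilyloxy)-4-methylpent-3-en-1-yl]-6-hydroxy-6,10-dimethyldodeca-2,10-dienoic acid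
Conditions: HF·pyridine, excess pyridine, THF, 0 °C
Reagents that add atoms: none
Why: Selective desilylation rests on the much higher lability of a triethylsilyl ether compared with the primary TBDPS ethers and the hindered secondary TBS ether toward buffered fluoride.

Step 22
Reactants: 32 the seco acid of step 21
Product: 34 (7R)-7-[(1R,4Z)-1-(tert-butyldimethylsilyloxy)-6-(tert-butyldiphenylsilyloxy)-4-methylhex-4-en-1-yl]-3-[(3Z)-5-(tert-butyldiphenylsilyloxy)-4-methylpent-3-en-1-yl]-7-methyl-6,7-dihydrooxepin-2(5H)-one, via mixed anhydride 33 (not isolated)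
Conditions: 2,4,6-trichlorobenzoyl chloride (2 equiv), Et3N (3 equiv), THF, rt; slow addition to 4-(dimethylamino)pyridine (6 equiv), toluene, 80 °C, about 1 mM
Reagents that add atoms: none
Why: In this Yamaguchi lactonisation the Z-alkene holds C2 and C5 on the same side and fully substituted C7 compresses the tether, so seven-membered acyl transfer to the only free hydroxyl should compete with intermolecular acylation at high dilution even though the nucleophile is tertiary.

Step 23
Reactants: 34 the tris-silylated lactone of step 22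
Product: 35 (7R)-7-[(1R,4Z)-1,6-dihydroxy-4-methylhex-4-en-1-yl]-3-[(3Z)-5-hydroxy-4-methylpent-3-en-1-yl]-7-methyl-6,7-dihydrooxepin-2(5H)-one (CNP0139192.1)
Conditions: n-Bu4NF/AcOH (1:1, 10 equiv), THF, rt → 40 °C
Reagents that add atoms: none
Why: Global fluoride desilylation is buffered with acetic acid so that the liberated C8 oxygen is protonated at once, which should suppress acyl migration from O1 to the C8 oxygen as well as lactone opening, and spares the acid-sensitive Z-allylic alcohols.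

## Compound list

1 | 2-methylcyclopentane-1,3-dione | CC1C(=O)CCC1=O | starting material
2 | acrolein | C=CC=O | starting material
3 | 3-(1-methyl-2,5-dioxocyclopentyl)propanal | CC1(CCC=O)C(=O)CCC1=O | intermediate
4 | 2-[2-(1,3-dioxolan-2-yl)ethyl]-2-methylcyclopentane-1,3-dione | CC1(CCC2OCCO2)C(=O)CCC1=O | intermediate
5 | (2R,3R)-2-[2-(1,3-dioxolan-2-yl)ethyl]-3-hydroxy-2-methylcyclopentan-1-one | O1CCOC1CC[C@]2(C)[C@H](O)CCC2=O | intermediate
6 | (2R,3R)-3-(tert-butyldimethylsilyloxy)-2-[2-(1,3-dioxolan-2-yl)ethyl]-2-methylcyclopentan-1-one | O1CCOC1CC[C@]2(C)[C@H](O[Si](C)(C)C(C)(C)C)CCC2=O | intermediate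
7 | Criegee adduct: 6 with C11 bearing OH and 3-chlorobenzoylperoxy | O1CCOC1CC[C@]2(C)[C@H](O[Si](C)(C)C(C)(C)C)CCC2(O)OOC(=O)c3cccc(Cl)c3 | intermediate
8 | (5R,6R)-5-(tert-butyldimethylsilyloxy)-6-[2-(1,3-dioxolan-2-yl)ethyl]-6-methyltetrahydro-2H-pyran-2-one | O1CCOC1CC[C@]2(C)[C@H](O[Si](C)(C)C(C)(C)C)CCC(=O)O2 | intermediate
9 | (5R,6R)-5-(tert-butyldimethylsilyloxy)-6-[2-(1,3-dioxolan-2-yl)ethyl]-6-methyltetrahydro-2H-pyran-2-ol | O1CCOC1CC[C@]2(C)[C@H](O[Si](C)(C)C(C)(C)C)CCC(O)O2 | intermediate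
10 | (4R,5R)-4-(tert-butyldimethylsilyloxy)-7-(1,3-dioxolan-2-yl)-5-hydroxy-5-methylheptanal (open form of 9) | O1CCOC1CC[C@@](C)(O)[C@H](O[Si](C)(C)C(C)(C)C)CCC=O | intermediate
11 | (3R,4R)-4-(tert-butyldimethylsilyloxy)-1-(1,3-dioxolan-2-yl)-3-methyloct-7-yn-3-ol | O1CCOC1CC[C@@](C)(O)[C@H](O[Si](C)(C)C(C)(C)C)CCC#C | intermediate
12 | methyl (6R,7R)-6-(tert-butyldimethylsilyloxy)-9-(1,3-dioxolan-2-yl)-7-(methoxycarbonyloxy)-7-methylnon-2-ynoate | O1CCOC1CC[C@@](C)(OC(=O)OC)[C@H](O[Si](C)(C)C(C)(C)C)CCC#CC(=O)OC | intermediate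
13 | lithium alkenyl(methyl)cuprate: 14 with Cu(CH3)Li in place of C12–H, copper cis to the new C11 methyl | O1CCOC1CC[C@@](C)(OC(=O)OC)[C@H](O[Si](C)(C)C(C)(C)C)CC/C(C)=C(/[Cu-]C)C(=O)OC.[Li+] | intermediate
14 | methyl (2Z,6R,7R)-6-(tert-butyldimethylsilyloxy)-9-(1,3-dioxolan-2-yl)-7-(methoxycarbonyloxy)-3,7-dimethylnon-2-enoate | O1CCOC1CC[C@@](C)(OC(=O)OC)[C@H](O[Si](C)(C)C(C)(C)C)CC/C(C)=C\C(=O)OC | intermediate
15 | (2Z,6R,7R)-6-(tert-butyldimethylsilyloxy)-9-(1,3-dioxolan-2-yl)-3,7-dimethylnon-2-ene-1,7-diol | O1CCOC1CC[C@@](C)(O)[C@H](O[Si](C)(C)C(C)(C)C)CC/C(C)=C\CO | intermediate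
16 | (3R,4R,7Z)-4-(tert-butyldimethylsilyloxy)-9-(tert-butyldiphenylsilyloxy)-1-(1,3-dioxolan-2-yl)-3,7-dimethylnon-7-en-3-ol | O1CCOC1CC[C@@](C)(O)[C@H](O[Si](C)(C)C(C)(C)C)CC/C(C)=C\CO[Si](c2ccccc2)(c3ccccc3)C(C)(C)C | intermediate
17 | triethylsilyl ether of 16 at the C7 oxygen | O1CCOC1CC[C@@](C)(O[Si](CC)(CC)CC)[C@H](O[Si](C)(C)C(C)(C)C)CC/C(C)=C\CO[Si](c2ccccc2)(c3ccccc3)C(C)(C)C | intermediate
18 | 2,6-lutidinium triflate: C4 bearing N-lutidinium and 2-(triethylsilyloxy)ethoxy | CC[Si](CC)(CC)OCCOC([n+]1c(C)cccc1C)CC[C@@](C)(O[Si](CC)(CC)CC)[C@H](O[Si](C)(C)C(C)(C)C)CC/C(C)=C\CO[Si](c2ccccc2)(c3ccccc3)C(C)(C)C.[O-]S(=O)(=O)C(F)(F)F | intermediate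
19 | (4R,5R,8Z)-5-(tert-butyldimethylsilyloxy)-10-(tert-butyldiphenylsilyloxy)-4,8-dimethyl-4-(triethylsilyloxy)dec-8-enal | O=CCC[C@@](C)(O[Si](CC)(CC)CC)[C@H](O[Si](C)(C)C(C)(C)C)CC/C(C)=C\CO[Si](c1ccccc1)(c2ccccc2)C(C)(C)C | intermediate
20 | propargyl alcohol | C#CCO | starting material
21 | 4-methyl-2,5-dihydro-1,2-oxamagnesole (cyclic alkenylmagnesium alkoxide) | CC1=C[Mg]OC1 | intermediate
22 | (Z)-3-iodo-2-methylprop-2-en-1-ol | OC/C(C)=C\I | intermediate
23 | tert-butyl{[(2Z)-3-iodo-2-methylprop-2-en-1-yl]oxy}diphenylsilane | CC(C)(C)[Si](c1ccccc1)(c2ccccc2)OC/C(C)=C\I | intermediate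
24 | tert-butyl{[(2Z)-2-methylpenta-2,4-dien-1-yl]oxy}diphenylsilane | CC(C)(C)[Si](c1ccccc1)(c2ccccc2)OC/C(C)=C\C=C | intermediate
25 | 9-[(3Z)-5-(tert-butyldiphenylsilyloxy)-4-methylpent-3-en-1-yl]-9-borabicyclo[3.3.1]nonane | CC(C)(C)[Si](c1ccccc1)(c2ccccc2)OC/C(C)=C\CCB3C4CCCC3CCC4 | intermediate
26 | (3Z)-5-(tert-butyldiphenylsilyloxy)-4-methylpent-3-en-1-ol | CC(C)(C)[Si](c1ccccc1)(c2ccccc2)OC/C(C)=C\CCO | intermediate
27 | tert-butyl{[(2Z)-5-iodo-2-methylpent-2-en-1-yl]oxy}diphenylsilane | CC(C)(C)[Si](c1ccccc1)(c2ccccc2)OC/C(C)=C\CCI | intermediate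
28 | ethyl 2-(diphenoxyphosphoryl)acetate | CCOC(=O)CP(=O)(Oc1ccccc1)Oc1ccccc1 | starting material
29 | ethyl (5Z)-7-(tert-butyldiphenylsilyloxy)-2-(diphenoxyphosphoryl)-6-methylhept-5-enoate | CCOC(=O)C(CC/C=C(/C)CO[Si](c1ccccc1)(c2ccccc2)C(C)(C)C)P(=O)(Oc3ccccc3)Oc4ccccc4 | intermediate
30 | ethyl (2Z,6R,7R,10Z)-7-(tert-butyldimethylsilyloxy)-12-(tert-butyldiphenylsilyloxy)-2-[(3Z)-5-(tert-butyldiphenylsilyloxy)-4-methylpent-3-en-1-yl]-6,10-dimethyl-6-(triethylsilyloxy)dodeca-2,10-dienoate | CCOC(=O)/C(CC/C=C(/C)CO[Si](c1ccccc1)(c2ccccc2)C(C)(C)C)=C\CC[C@@](C)(O[Si](CC)(CC)CC)[C@H](O[Si](C)(C)C(C)(C)C)CC/C(C)=C\CO[Si](c3ccccc3)(c4ccccc4)C(C)(C)C | intermediate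
31 | carboxylic acid corresponding to 30 | OC(=O)/C(CC/C=C(/C)CO[Si](c1ccccc1)(c2ccccc2)C(C)(C)C)=C\CC[C@@](C)(O[Si](CC)(CC)CC)[C@H](O[Si](C)(C)C(C)(C)C)CC/C(C)=C\CO[Si](c3ccccc3)(c4ccccc4)C(C)(C)C | intermediate
32 | seco acid: 31 with free C7–OH | OC(=O)/C(CC/C=C(/C)CO[Si](c1ccccc1)(c2ccccc2)C(C)(C)C)=C\CC[C@@](C)(O)[C@H](O[Si](C)(C)C(C)(C)C)CC/C(C)=C\CO[Si](c3ccccc3)(c4ccccc4)C(C)(C)C | intermediate
33 | mixed anhydride of 32 and 2,4,6-trichlorobenzoic acid | Clc1cc(Cl)cc(Cl)c1C(=O)OC(=O)/C(CC/C=C(/C)CO[Si](c2ccccc2)(c3ccccc3)C(C)(C)C)=C\CC[C@@](C)(O)[C@H](O[Si](C)(C)C(C)(C)C)CC/C(C)=C\CO[Si](c4ccccc4)(c5ccccc5)C(C)(C)C | intermediate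
34 | (7R)-7-[(1R,4Z)-1-(tert-butyldimethylsilyloxy)-6-(tert-butyldiphenylsilyloxy)-4-methylhex-4-en-1-yl]-3-[(3Z)-5-(tert-butyldiphenylsilyloxy)-4-methylpent-3-en-1-yl]-7-methyl-6,7-dihydrooxepin-2(5H)-one | C/C(=C/CCC1=CCC[C@](C)([C@H](O[Si](C)(C)C(C)(C)C)CC/C(C)=C\CO[Si](c2ccccc2)(c3ccccc3)C(C)(C)C)OC1=O)CO[Si](c4ccccc4)(c5ccccc5)C(C)(C)C | intermediate
35 | (7R)-7-[(1R,4Z)-1,6-dihydroxy-4-methylhex-4-en-1-yl]-3-[(3Z)-5-hydroxy-4-methylpent-3-en-1-yl]-7-methyl-6,7-dihydrooxepin-2(5H)-one | C/C(=C/CCC1=CCC[C@](C)([C@H](O)CC/C(C)=C\CO)OC1=O)CO | target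

## Step count and risks

Total step count: 23. Longest linear sequence: 17 (steps 1–12 and 19–23). The chain-A branch (steps 13–18) joins at step 19.

**Risk 1, step 22 (lactonisation).**
- What may go wrong: acyl transfer to the crowded tertiary C7–OH may be too slow. Intermolecular acylation, or Z-to-E isomerisation of the activated enoate by reversible addition of the pyridine base, could then take over.
- Fallback: the O1–C2 bond is made first and the ring is closed at C3=C4. It sets out from 16 and 27 and returns at 34.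
- Iodide 27 alkylates triethyl phosphonoacetate (NaH, THF/DMF) to give ethyl (5Z)-7-(tert-butyldiphenylsilyloxy)-2-(diethoxyphosphoryl)-6-methylhept-5-enoate F1.
- NaOH in aqueous EtOH at rt cleaves only the carboxylic ester and gives the phosphono acid F2.
- Dicyclohexylcarbodiimide in CH2Cl2 dehydrates F2 to the phosphonoketene F3. This small, linear acylating agent is known to esterify tertiary alcohols, and it is captured by C7–OH of 16 to give the tertiary phosphonoacetate F4.
- AcOH/THF/H2O at 45 °C removes the dioxolane to give the aldehyde F5.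
- LiCl/DBU in MeCN at high dilution (Masamune–Roush conditions) closes the ring by intramolecular Horner–Wadsworth–Emmons reaction. The seven-membered ring allows only the cis (Z) alkene, so 34 results.

**Risk 2, step 19 (Ando olefination).**
- What may go wrong: the α-branched phosphonate anion may add sluggishly, the aldehyde may enolise, or Z-selectivity may erode through reversible addition.
- Fallback: the alkene geometry is fixed by stepwise substitution of a gem-dibromide. It sets out from 19 and 27 and returns at 31, bypassing 30.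
- Ramirez olefination of 19 (CBr4, PPh3, CH2Cl2, 0 °C) gives the 1,1-dibromoalkene F6.
- Zinc dust with LiCl in THF converts 27 to the alkylzinc iodide F7.
- Negishi coupling with PdCl2(DPEphos) [DPEphos = bis(2-diphenylphosphinophenyl) ether] replaces only the less hindered bromine trans to C5 and gives the (Z)-bromoalkene F8.
- Bromine–lithium exchange (t-BuLi, Et2O, −78 °C) gives the configurationally stable alkenyllithium F9, and CO2 then delivers acid 31 with the carboxyl group cis to C5.

**Risk 3, step 3 (desymmetrisation).**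
- What may go wrong: discrimination between the two ring faces (methyl against a primary alkyl chain) or between the two carbonyl groups may be insufficient, and over-reduction to the diol may occur.
- Fallback: boron hydride delivery is replaced by metal–ligand bifunctional asymmetric transfer hydrogenation. It sets out from 4 and returns at 5.
- Conditions: RuCl[(R,R)-TsDPEN](p-cymene) (1–2 mol %), HCO2H/Et3N (5:2), rt. This outer-sphere process is known for 2,2-disubstituted cyclopentane-1,3-diones and normally halts at the ketol.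
- The ligand antipode is to be fixed by Mosher ester analysis of 5. The detour makes no compound outside the list (F0).

## Further compounds

F1 | step 22 | ethyl (5Z)-7-(tert-butyldiphenylsilyloxy)-2-(diethoxyphosphoryl)-6-methylhept-5-enoate | CCOC(=O)C(CC/C=C(/C)CO[Si](c1ccccc1)(c2ccccc2)C(C)(C)C)P(=O)(OCC)OCC
F2 | step 22 | (5Z)-7-(tert-butyldiphenylsilyloxy)-2-(diethoxyphosphoryl)-6-methylhept-5-enoic acid | OC(=O)C(CC/C=C(/C)CO[Si](c1ccccc1)(c2ccccc2)C(C)(C)C)P(=O)(OCC)OCC
F3 | step 22 | phosphonoketene from F2 | O=C=C(CC/C=C(/C)CO[Si](c1ccccc1)(c2ccccc2)C(C)(C)C)P(=O)(OCC)OCC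
F4 | step 22 | ester of the C7 oxygen of 16 with F2 | O1CCOC1CC[C@@](C)(OC(=O)C(CC/C=C(/C)CO[Si](c2ccccc2)(c3ccccc3)C(C)(C)C)P(=O)(OCC)OCC)[C@H](O[Si](C)(C)C(C)(C)C)CC/C(C)=C\CO[Si](c4ccccc4)(c5ccccc5)C(C)(C)C
F5 | step 22 | C4 aldehyde from F4 | O=CCC[C@@](C)(OC(=O)C(CC/C=C(/C)CO[Si](c1ccccc1)(c2ccccc2)C(C)(C)C)P(=O)(OCC)OCC)[C@H](O[Si](C)(C)C(C)(C)C)CC/C(C)=C\CO[Si](c3ccccc3)(c4ccccc4)C(C)(C)C
F6 | step 19 | 1,1-dibromoalkene from 19 | BrC(Br)=CCC[C@@](C)(O[Si](CC)(CC)CC)[C@H](O[Si](C)(C)C(C)(C)C)CC/C(C)=C\CO[Si](c1ccccc1)(c2ccccc2)C(C)(C)C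
F7 | step 19 | [(3Z)-5-(tert-butyldiphenylsilyloxy)-4-methylpent-3-en-1-yl]zinc iodide | I[Zn]CC/C=C(/C)CO[Si](c1ccccc1)(c2ccccc2)C(C)(C)C
F8 | step 19 | (Z)-bromoalkene: 31 with Br in place of CO2H | Br/C(CC/C=C(/C)CO[Si](c1ccccc1)(c2ccccc2)C(C)(C)C)=C\CC[C@@](C)(O[Si](CC)(CC)CC)[C@H](O[Si](C)(C)C(C)(C)C)CC/C(C)=C\CO[Si](c3ccccc3)(c4ccccc4)C(C)(C)C
F9 | step 19 | alkenyllithium from F8 | [Li]/C(CC/C=C(/C)CO[Si](c1ccccc1)(c2ccccc2)C(C)(C)C)=C\CC[C@@](C)(O[Si](CC)(CC)CC)[C@H](O[Si](C)(C)C(C)(C)C)CC/C(C)=C\CO[Si](c3ccccc3)(c4ccccc4)C(C)(C)C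
F0 | step 3 | none | none
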